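The cyclohexane ring C13–C14–C15–C8–C7–C12 carries oxygen at C13 and at C15 (with its methyl C16): the 1,3-pattern of an aldol between the two acetyl groups of acetylacetone. Its C7–C12 bond is the fusion bond to the cyclopentanone. The ring is therefore first made too small: De Mayo [2+2] photocycloaddition of acetylacetone to the C7=C12 double bond of cyclopentene 10 (one silyl ether, two 3-silyloxypropyl arms) gives cyclobutanol C13–C8–C7–C12, and retro-aldol opening followed by aldol condensation inserts C14–C15, giving the cis-hydrindenone with quaternary C12 in one operation. Double N-alkylation then closes the azonane and the C3=C4 enone is introduced last.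

Key step: step 5

Remark on atom labels: Lycopodium numbering is used throughout: N–C1–C2–C3=C4–C5(=O)–C6–C7–C8–C15(C16)–C14–C13–C12; C12 is also bonded to C4, C7 and C11; C11–C10–C9–N.
Remark on the source of chirality: (R)-4-(tert-butyldimethylsilyloxy)cyclopent-2-en-1-one is assumed to be bought enantiopure; its silyloxy carbon becomes C5, controls C4, C7 and C12, and is finally oxidised to the ketone.

Step 1
Reactants: 1 (R)-4-(tert-butyldimethylsilyloxy)cyclopent-2-en-1-one
Product: 2 (R)-4-(tert-butyldimethylsilyloxy)-2-iodocyclopent-2-en-1-one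
Conditions: I2, pyridine, CH2Cl2, 0 °C → rt
Reagents that add atoms: iodine, II
Why: α-Iodination of the enone by pyridine addition, iodination of the enolate and elimination (Johnson α-iodoenone synthesis); the silyloxy stereocentre is not involved.

Step 2
Reactants: 2 (R)-4-(tert-butyldimethylsilyloxy)-2-iodocyclopent-2-en-1-one; 3 allyloxy(tert-butyl)dimethylsilane
Product: 5 (R)-4-(tert-butyldimethylsilyloxy)-2-[3-(tert-butyldimethylsilyloxy)propyl]cyclopent-2-en-1-one, via alkylborane 4 (not isolated)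
Conditions: 3, 9-BBN, THF, rt; then 2, PdCl2(dppf) (cat.), AsPh3, Cs2CO3, DMF–THF–H2O, rt
Reagents that add atoms: none
Why: Anti-Markovnikov hydroboration gives the primary alkylborane, which couples with the α-iodoenone in a B-alkyl Suzuki–Miyaura reaction under the mild conditions established for 2-iodo-4-silyloxycyclopentenones, so the base-labile β-silyloxy ketone should survive.

Step 3
Reactants: 5 (R)-4-(tert-butyldimethylsilyloxy)-2-[3-(tert-butyldimethylsilyloxy)propyl]cyclopent-2-en-1-one; 6 (3-bromopropoxy)(tert-butyl)dimethylsilane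
Product: 9 (3R,4R)-4-(tert-butyldimethylsilyloxy)-2,3-bis[3-(tert-butyldimethylsilyloxy)propyl]cyclopent-1-en-1-yl trifluoromethanesulfonate, via Grignard reagent 7 (not isolated), via magnesium enolate 8 (not isolated)
Conditions: 6, Mg, THF; CuBr·SMe2 (0.5 equiv per Grignard), THF, −78 °C; 5, −78 °C; then Comins' reagent, −78 → 0 °C
Reagents that add atoms: Comins' reagent [N-(5-chloropyridin-2-yl)bis(trifluoromethanesulfonimide)], FC(F)(F)S(=O)(=O)N(c1ccc(Cl)cn1)S(=O)(=O)C(F)(F)F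
Why: Cuprate 1,4-addition occurs trans to the silyloxy group (this sets C4), and the regiodefined enolate is O-triflated cold, before it can equilibrate and expel silanolate (conjugate addition–enolate triflation).

Step 4
Reactants: 9 (3R,4R)-4-(tert-butyldimethylsilyloxy)-2,3-bis[3-(tert-butyldimethylsilyloxy)propyl]cyclopent-1-en-1-yl trifluoromethanesulfonate
Product: 10 (1R,2R)-1-(tert-butyldimethylsilyloxy)-2,3-bis[3-(tert-butyldimethylsilyloxy)propyl]cyclopent-3-ene
Conditions: Pd(OAc)2 (cat.), PPh3, Bu3N, HCO2H, DMF, 60 °C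
Reagents that add atoms: none
Why: Palladium-catalysed formate reduction of the enol triflate (Cacchi conditions) replaces OTf by H without moving the double bond, giving the trisubstituted C7=C12 alkene.

Step 5
Reactants: 10 (1R,2R)-1-(tert-butyldimethylsilyloxy)-2,3-bis[3-(tert-butyldimethylsilyloxy)propyl]cyclopent-3-ene; 11 pentane-2,4-dione
Product: 14 (2R,3R,3aS,7aS)-2-(tert-butyldimethylsilyloxy)-3,3a-bis[3-(tert-butyldimethylsilyloxy)propyl]-6-methyl-1,2,3,3a,7,7a-hexahydro-4H-inden-4-one, via cyclobutanol photoadduct 12 (not isolated), via 1,5-diketone 13 (not isolated)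
Conditions: 11 (excess), MeCN, hν (300 nm), rt; evaporate excess 11; then NaOMe, MeOH, 50 °C
Reagents that add atoms: none
Why: Excitation of the hydrogen-bonded enol of 11 and [2+2] photocycloaddition to C7=C12 gives cis-fused cyclobutanol 12 (new bonds C12–C13 and C7–C8), which opens by retro-aldol cleavage of C13–C8 to diketone 13; methoxide then forms C14–C15 by aldol condensation, so the four cyclobutane carbons C13, C8, C7 and C12 end in a six-membered ring enlarged by C14 and C15. The closest known chemistry is the De Mayo reaction followed by a Robinson-type aldol condensation, a formal two-carbon ring expansion of a cyclobutanol. The four-membered ring closes by stepwise [2+2] cycloaddition through a 1,4-biradical, and the six-membered ring by 6-(enolendo)-exo-trig aldol addition with E1cB dehydration. The new stereocentres are C7 and C12: the cyclobutane can only be cis-fused to the cyclopentene, and the diketone should add anti to the allylic C4 side chain, which places C13 trans and C11 cis to that chain. The step needs head-to-tail orientation, which the more stable biradical (tertiary at C12, oxygen-substituted at C13) should secure, and the right aldol mode, which is favoured because the C14 enolate attacks the unhindered C15 ketone whereas the alternative attacks the neopentyl C13 ketone.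

Step 6
Reactants: 14 (2R,3R,3aS,7aS)-2-(tert-butyldimethylsilyloxy)-3,3a-bis[3-(tert-butyldimethylsilyloxy)propyl]-6-methyl-1,2,3,3a,7,7a-hexahydro-4H-inden-4-one
Product: 15 (2R,3R,3aS,4S,7aS)-2-(tert-butyldimethylsilyloxy)-3,3a-bis[3-(tert-butyldimethylsilyloxy)propyl]-6-methyl-2,3,3a,4,7,7a-hexahydro-1H-inden-4-ol
Conditions: NaBH4, CeCl3·7H2O, MeOH, −40 °C
Reagents that add atoms: none
Why: Luche 1,2-reduction, in which hydride should add to the convex face, anti to the pseudo-axial C4 of the cis-fused cyclopentane and its silyloxy group, giving the pseudo-equatorial C13 alcohol.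

Step 7
Reactants: 15 (2R,3R,3aS,4S,7aS)-2-(tert-butyldimethylsilyloxy)-3,3a-bis[3-(tert-butyldimethylsilyloxy)propyl]-6-methyl-2,3,3a,4,7,7a-hexahydro-1H-inden-4-ol
Product: 16 (2R,3R,3aS,4R,5R,6S,7aR)-2-(tert-butyldimethylsilyloxy)-3,3a-bis[3-(tert-butyldimethylsilyloxy)propyl]-5,6-epoxy-6-methyloctahydro-1H-inden-4-ol
Conditions: VO(acac)2 (cat.), t-BuOOH, CH2Cl2, 0 °C → rt
Reagents that add atoms: tert-butyl hydroperoxide, CC(C)(C)OO
Why: Vanadium-catalysed hydroxyl-directed epoxidation delivers oxygen to the C14=C15 face syn to the C13 hydroxyl, which sets the C15–O bond cis to C13–O.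

Step 8
Reactants: 16 (2R,3R,3aS,4R,5R,6S,7aR)-2-(tert-butyldimethylsilyloxy)-3,3a-bis[3-(tert-butyldimethylsilyloxy)propyl]-5,6-epoxy-6-methyloctahydro-1H-inden-4-ol
Product: 17 (2R,3R,3aS,4S,6S,7aR)-2-(tert-butyldimethylsilyloxy)-3,3a-bis[3-(tert-butyldimethylsilyloxy)propyl]-6-methyloctahydro-1H-indene-4,6-diol
Conditions: Red-Al, THF, 0 °C → rt
Reagents that add atoms: none
Why: Hydride opening of the 2,3-epoxy alcohol occurs by SN2 attack at the secondary C14 and not at the fully substituted C15, giving the cis-1,3-diol with retention at C15.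

Step 9
Reactants: 17 (2R,3R,3aS,4S,6S,7aR)-2-(tert-butyldimethylsilyloxy)-3,3a-bis[3-(tert-butyldimethylsilyloxy)propyl]-6-methyloctahydro-1H-indene-4,6-diol
Product: 18 (2R,3R,3aS,4S,6S,7aR)-2-(tert-butyldimethylsilyloxy)-3,3a-bis[3-(tert-butyldimethylsilyloxy)propyl]-6-methyloctahydro-1H-indene-4,6-diyl diacetate
Conditions: Ac2O, Et3N, DMAP, CH2Cl2, 40 °C
Reagents that add atoms: acetic anhydride, CC(=O)OC(C)=O
Why: DMAP-catalysed acetylation (Steglich conditions) esterifies the secondary and, on warming, the tertiary hydroxyl without touching a stereocentre.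

Step 10
Reactants: 18 (2R,3R,3aS,4S,6S,7aR)-2-(tert-butyldimethylsilyloxy)-3,3a-bis[3-(tert-butyldimethylsilyloxy)propyl]-6-methyloctahydro-1H-indene-4,6-diyl diacetate
Product: 19 (2R,3R,3aS,4S,6S,7aR)-3,3a-bis(3-bromopropyl)-2-(tert-butyldimethylsilyloxy)-6-methyloctahydro-1H-indene-4,6-diyl diacetate
Conditions: Ph3PBr2, CH2Cl2, 0 °C → rt
Reagents that add atoms: dibromotriphenylphosphorane, BrP(Br)(c1ccccc1)(c1ccccc1)c1ccccc1
Why: Direct conversion of primary silyl ethers into bromides (O-phosphonium formation, loss of silyl bromide, SN2 by bromide), which the hindered secondary silyl ether on the cyclopentane should undergo much more slowly.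

Step 11
Reactants: 19 (2R,3R,3aS,4S,6S,7aR)-3,3a-bis(3-bromopropyl)-2-(tert-butyldimethylsilyloxy)-6-methyloctahydro-1H-indene-4,6-diyl diacetate; 20 2-nitrobenzenesulfonamide
Product: 22 (1S,2S,4S,6R,8R,9R)-8-(tert-butyldimethylsilyloxy)-4-methyl-13-(2-nitrophenylsulfonyl)-13-azatricyclo[7.7.0.0^{1,6}]hexadecane-2,4-diyl diacetate, via monoalkylated sulfonamide 21 (not isolated)
Conditions: 20, Cs2CO3, Bu4NI (cat.), DMF, 60 °C, high dilution (slow addition of 19)
Reagents that add atoms: none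
Why: Double N-alkylation of the nosyl amide (Fukuyama-type), in which the second alkylation closes the nine-membered ring, helped by the cis arrangement of the two arms on C4 and C12, the caesium base and high dilution.

Step 12
Reactants: 22 (1S,2S,4S,6R,8R,9R)-8-(tert-butyldimethylsilyloxy)-4-methyl-13-(2-nitrophenylsulfonyl)-13-azatricyclo[7.7.0.0^{1,6}]hexadecane-2,4-diyl diacetate
Product: 23 (1S,2S,4S,6R,8R,9R)-8-hydroxy-4-methyl-13-(2-nitrophenylsulfonyl)-13-azatricyclo[7.7.0.0^{1,6}]hexadecane-2,4-diyl diacetate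
Conditions: HF·pyridine, pyridine, THF, rt
Reagents that add atoms: none
Why: Buffered fluoride cleavage of the remaining secondary silyl ether, to which the acetates and the sulfonamide are inert.

Step 13
Reactants: 23 (1S,2S,4S,6R,8R,9R)-8-hydroxy-4-methyl-13-(2-nitrophenylsulfonyl)-13-azatricyclo[7.7.0.0^{1,6}]hexadecane-2,4-diyl diacetate
Product: 24 (1S,2S,4S,6S,9R)-4-methyl-13-(2-nitrophenylsulfonyl)-8-oxo-13-azatricyclo[7.7.0.0^{1,6}]hexadecane-2,4-diyl diacetate
Conditions: Dess–Martin periodinane, NaHCO3, CH2Cl2, rt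
Reagents that add atoms: none
Why: Dess–Martin oxidation of the secondary alcohol to the C5 cyclopentanone under buffered conditions.

Step 14
Reactants: 24 (1S,2S,4S,6S,9R)-4-methyl-13-(2-nitrophenylsulfonyl)-8-oxo-13-azatricyclo[7.7.0.0^{1,6}]hexadecane-2,4-diyl diacetate
Product: 26 (1S,2S,4S,6S,9E)-4-methyl-13-(2-nitrophenylsulfonyl)-8-oxo-13-azatricyclo[7.7.0.0^{1,6}]hexadec-9-ene-2,4-diyl diacetate, via silyl enol ether 25 (not isolated)
Conditions: TMSOTf, Et3N, CH2Cl2, 0 → 40 °C (equilibrating); evaporate; Pd(OAc)2, MeCN, rt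
Reagents that add atoms: none
Why: Soft enolisation under equilibrating conditions should give the more substituted C4=C5 silyl enol ether, and Saegusa–Ito oxidation through the C4 palladium enolate can eliminate a β-hydride only from C3 because C12 is quaternary, giving the exocyclic enone whose geometry the nine-membered ring fixes as the cis-cycloalkene (9E).

Step 15
Reactants: 26 (1S,2S,4S,6S,9E)-4-methyl-13-(2-nitrophenylsulfonyl)-8-oxo-13-azatricyclo[7.7.0.0^{1,6}]hexadec-9-ene-2,4-diyl diacetate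
Product: 27 (1S,2S,4S,6S,9E)-4-methyl-8-oxo-13-azatricyclo[7.7.0.0^{1,6}]hexadec-9-ene-2,4-diyl diacetate
Conditions: PhSH, K2CO3, MeCN, rt
Reagents that add atoms: none
Why: Fukuyama nosyl cleavage (thiolate addition to the nitroarene, loss of SO2) releases the secondary amine without acid or strong base, so both acetates and the enone should survive; reversible thiol addition to the enone drains back as the thiol is consumed.

Compound list
1 | (R)-4-(tert-butyldimethylsilyloxy)cyclopent-2-en-1-one | O=C1C[C@@H](O[Si](C)(C)C(C)(C)C)C=C1 | starting material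
2 | (R)-4-(tert-butyldimethylsilyloxy)-2-iodocyclopent-2-en-1-one | O=C1C[C@@H](O[Si](C)(C)C(C)(C)C)C=C1I | intermediate
3 | allyloxy(tert-butyl)dimethylsilane | C=CCO[Si](C)(C)C(C)(C)C | starting material
4 | 9-[3-(tert-butyldimethylsilyloxy)propyl]-9-borabicyclo[3.3.1]nonane | CC(C)(C)[Si](C)(C)OCCCB1C2CCCC1CCC2 | intermediate
5 | (R)-4-(tert-butyldimethylsilyloxy)-2-[3-(tert-butyldimethylsilyloxy)propyl]cyclopent-2-en-1-one | O=C1C[C@@H](O[Si](C)(C)C(C)(C)C)C=C1CCCO[Si](C)(C)C(C)(C)C | intermediate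
6 | (3-bromopropoxy)(tert-butyl)dimethylsilane | BrCCCO[Si](C)(C)C(C)(C)C | starting material
7 | [3-(tert-butyldimethylsilyloxy)propyl]magnesium bromide | Br[Mg]CCCO[Si](C)(C)C(C)(C)C | intermediate
8 | bromomagnesium (3R,4R)-4-(tert-butyldimethylsilyloxy)-2,3-bis[3-(tert-butyldimethylsilyloxy)propyl]cyclopent-1-en-1-olate | Br[Mg]OC1=C(CCCO[Si](C)(C)C(C)(C)C)[C@@H](CCCO[Si](C)(C)C(C)(C)C)[C@H](O[Si](C)(C)C(C)(C)C)C1 | intermediate
9 | (3R,4R)-4-(tert-butyldimethylsilyloxy)-2,3-bis[3-(tert-butyldimethylsilyloxy)propyl]cyclopent-1-en-1-yl trifluoromethanesulfonate | O=S(=O)(OC1=C(CCCO[Si](C)(C)C(C)(C)C)[C@@H](CCCO[Si](C)(C)C(C)(C)C)[C@H](O[Si](C)(C)C(C)(C)C)C1)C(F)(F)F | intermediate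
10 | (1R,2R)-1-(tert-butyldimethylsilyloxy)-2,3-bis[3-(tert-butyldimethylsilyloxy)propyl]cyclopent-3-ene | CC(C)(C)[Si](C)(C)O[C@@H]1CC=C(CCCO[Si](C)(C)C(C)(C)C)[C@H]1CCCO[Si](C)(C)C(C)(C)C | intermediate
11 | pentane-2,4-dione (acetylacetone) | CC(=O)CC(C)=O | starting material
12 | 1-[(1S,2R,3R,5R)-7-hydroxy-7-methyl-3-(tert-butyldimethylsilyloxy)-1,2-bis[3-(tert-butyldimethylsilyloxy)propyl]bicyclo[3.2.0]heptan-6-yl]ethan-1-one (cis-fused; epimers at C6 and C7) | CC(=O)C1[C@H]2C[C@@H](O[Si](C)(C)C(C)(C)C)[C@H](CCCO[Si](C)(C)C(C)(C)C)[C@@]2(CCCO[Si](C)(C)C(C)(C)C)C1(C)O | intermediate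
13 | 1-[(1R,2S,3R,4R)-2-acetyl-4-(tert-butyldimethylsilyloxy)-2,3-bis[3-(tert-butyldimethylsilyloxy)propyl]cyclopentyl]propan-2-one | CC(=O)C[C@H]1C[C@@H](O[Si](C)(C)C(C)(C)C)[C@H](CCCO[Si](C)(C)C(C)(C)C)[C@@]1(CCCO[Si](C)(C)C(C)(C)C)C(C)=O | intermediate
14 | (2R,3R,3aS,7aS)-2-(tert-butyldimethylsilyloxy)-3,3a-bis[3-(tert-butyldimethylsilyloxy)propyl]-6-methyl-1,2,3,3a,7,7a-hexahydro-4H-inden-4-one | O=C1C=C(C)C[C@H]2C[C@@H](O[Si](C)(C)C(C)(C)C)[C@H](CCCO[Si](C)(C)C(C)(C)C)[C@]21CCCO[Si](C)(C)C(C)(C)C | intermediate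
15 | (2R,3R,3aS,4S,7aS)-2-(tert-butyldimethylsilyloxy)-3,3a-bis[3-(tert-butyldimethylsilyloxy)propyl]-6-methyl-2,3,3a,4,7,7a-hexahydro-1H-inden-4-ol | O[C@H]1C=C(C)C[C@H]2C[C@@H](O[Si](C)(C)C(C)(C)C)[C@H](CCCO[Si](C)(C)C(C)(C)C)[C@]21CCCO[Si](C)(C)C(C)(C)C | intermediate
16 | (2R,3R,3aS,4R,5R,6S,7aR)-2-(tert-butyldimethylsilyloxy)-3,3a-bis[3-(tert-butyldimethylsilyloxy)propyl]-5,6-epoxy-6-methyloctahydro-1H-inden-4-ol (epoxide cis to the hydroxyl) | O[C@H]1[C@H]3O[C@@]3(C)C[C@H]2C[C@@H](O[Si](C)(C)C(C)(C)C)[C@H](CCCO[Si](C)(C)C(C)(C)C)[C@]21CCCO[Si](C)(C)C(C)(C)C | intermediate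
17 | (2R,3R,3aS,4S,6S,7aR)-2-(tert-butyldimethylsilyloxy)-3,3a-bis[3-(tert-butyldimethylsilyloxy)propyl]-6-methyloctahydro-1H-indene-4,6-diol | O[C@H]1C[C@@](C)(O)C[C@H]2C[C@@H](O[Si](C)(C)C(C)(C)C)[C@H](CCCO[Si](C)(C)C(C)(C)C)[C@]21CCCO[Si](C)(C)C(C)(C)C | intermediate
18 | (2R,3R,3aS,4S,6S,7aR)-2-(tert-butyldimethylsilyloxy)-3,3a-bis[3-(tert-butyldimethylsilyloxy)propyl]-6-methyloctahydro-1H-indene-4,6-diyl diacetate | CC(=O)O[C@H]1C[C@@](C)(OC(C)=O)C[C@H]2C[C@@H](O[Si](C)(C)C(C)(C)C)[C@H](CCCO[Si](C)(C)C(C)(C)C)[C@]21CCCO[Si](C)(C)C(C)(C)C | intermediate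
19 | (2R,3R,3aS,4S,6S,7aR)-3,3a-bis(3-bromopropyl)-2-(tert-butyldimethylsilyloxy)-6-methyloctahydro-1H-indene-4,6-diyl diacetate | CC(=O)O[C@H]1C[C@@](C)(OC(C)=O)C[C@H]2C[C@@H](O[Si](C)(C)C(C)(C)C)[C@H](CCCBr)[C@]21CCCBr | intermediate
20 | 2-nitrobenzenesulfonamide | NS(=O)(=O)c1ccccc1[N+](=O)[O-] | starting material
21 | (2R,3R,3aS,4S,6S,7aR)-3-(3-bromopropyl)-2-(tert-butyldimethylsilyloxy)-6-methyl-3a-[3-(2-nitrophenylsulfonylamino)propyl]octahydro-1H-indene-4,6-diyl diacetate (or its isomer alkylated first at the other arm) | CC(=O)O[C@H]1C[C@@](C)(OC(C)=O)C[C@H]2C[C@@H](O[Si](C)(C)C(C)(C)C)[C@H](CCCBr)[C@]21CCCNS(=O)(=O)c3ccccc3[N+](=O)[O-] | intermediate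
22 | (1S,2S,4S,6R,8R,9R)-8-(tert-butyldimethylsilyloxy)-4-methyl-13-(2-nitrophenylsulfonyl)-13-azatricyclo[7.7.0.0^{1,6}]hexadecane-2,4-diyl diacetate | CC(=O)O[C@H]1C[C@@](C)(OC(C)=O)C[C@H]2C[C@@H](O[Si](C)(C)C(C)(C)C)[C@@H]3CCCN(S(=O)(=O)c4ccccc4[N+](=O)[O-])CCC[C@@]321 | intermediate
23 | (1S,2S,4S,6R,8R,9R)-8-hydroxy-4-methyl-13-(2-nitrophenylsulfonyl)-13-azatricyclo[7.7.0.0^{1,6}]hexadecane-2,4-diyl diacetate | CC(=O)O[C@H]1C[C@@](C)(OC(C)=O)C[C@H]2C[C@@H](O)[C@@H]3CCCN(S(=O)(=O)c4ccccc4[N+](=O)[O-])CCC[C@@]321 | intermediate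
24 | (1S,2S,4S,6S,9R)-4-methyl-13-(2-nitrophenylsulfonyl)-8-oxo-13-azatricyclo[7.7.0.0^{1,6}]hexadecane-2,4-diyl diacetate | CC(=O)O[C@H]1C[C@@](C)(OC(C)=O)C[C@H]2CC(=O)[C@@H]3CCCN(S(=O)(=O)c4ccccc4[N+](=O)[O-])CCC[C@@]321 | intermediate
25 | (1S,2S,4S,6S)-4-methyl-13-(2-nitrophenylsulfonyl)-8-(trimethylsilyloxy)-13-azatricyclo[7.7.0.0^{1,6}]hexadec-8-ene-2,4-diyl diacetate | CC(=O)O[C@H]1C[C@@](C)(OC(C)=O)C[C@H]2CC(O[Si](C)(C)C)=C3CCCN(S(=O)(=O)c4ccccc4[N+](=O)[O-])CCC[C@@]321 | intermediate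
26 | (1S,2S,4S,6S,9E)-4-methyl-13-(2-nitrophenylsulfonyl)-8-oxo-13-azatricyclo[7.7.0.0^{1,6}]hexadec-9-ene-2,4-diyl diacetate | CC(=O)O[C@H]1C[C@@](C)(OC(C)=O)C[C@H]2CC(=O)/C3=C/CCN(S(=O)(=O)c4ccccc4[N+](=O)[O-])CCC[C@@]321 | intermediate
27 | (1S,2S,4S,6S,9E)-4-methyl-8-oxo-13-azatricyclo[7.7.0.0^{1,6}]hexadec-9-ene-2,4-diyl diacetate (CNP0120442.1) | CC(=O)O[C@H]1C[C@@](C)(OC(C)=O)C[C@H]2CC(=O)/C3=C/CCNCCC[C@@]321 | target

Total step count: 15. Longest linear sequence: 15 steps (1 → 27); compounds 3, 6, 11 and 20 are bought.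

Steps most likely to fail

Step 5 (key step). The excited enol of acetylacetone is short-lived and may be intercepted poorly by the hindered alkene used as the limiting component. It may also add head-to-head or to the face syn to the C4 chain, and the diketone may close in the alternative aldol sense. The fallback sets out from 10 and comes back at 14. Irradiation of 10 with 2,2,6-trimethyl-4H-1,3-dioxin-4-one (300 nm, MeCN–acetone), a more efficient chromophore with reliable head-to-tail orientation, should give the isolable cyclobutane-fused dioxanone photoadduct F1. NaOMe in MeOH–THF at 50 °C opens the lactone acetal, the cyclobutanolate undergoes retro-aldol cleavage to the keto ester F2 (not isolated), and Claisen condensation of the C14 enolate onto the ester closes the cyclohexane-1,3-dione F3, again a four-to-six ring expansion. O-Triflation at the oxygen remote from the quaternary carbon (Tf2O, 2,6-lutidine, CH2Cl2, −78 °C) gives the vinylogous acyl triflate F4, and Me2CuLi (THF, −78 °C, addition–elimination) installs C16 to give 14.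

Step 14. Enolisation may be diverted to the less hindered C6, which would lead to the endocyclic C6=C7 enone after palladium oxidation. The fallback sets out from 24 and comes back at 26. Sulfuryl chloride (CH2Cl2, 0 °C) chlorinates ketones through the acid-equilibrated enol at the more substituted α-carbon and should give the tertiary α-chloro ketone F5. Dehydrochlorination with Li2CO3 and LiBr in DMF at 100 °C can only occur towards C3 and gives 26.

Step 11. Intermolecular oligomerisation may outrun closure of the nine-membered ring by the weakly nucleophilic monoalkylated sulfonamide anion. The fallback sets out from 19 and comes back at 22. Benzylamine (1 equiv), K2CO3 and NaI in MeCN at 80 °C under high dilution should give, through the more nucleophilic secondary amine, the N-benzyl azonane F6. Hydrogenolysis (H2, Pd(OH)2/C, EtOH; no reducible group is present at this stage) gives the secondary amine F7, and 2-nitrobenzenesulfonyl chloride with Et3N in CH2Cl2 gives 22.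

Further compounds
F1 | step 5 | head-to-tail photoadduct of 10 and 2,2,6-trimethyl-4H-1,3-dioxin-4-one: cis-fused cyclobutane carrying the 2,2-dimethyl-1,3-dioxan-4-one ring anti to the cyclopentane, with methyl and ring oxygen on C13 and the lactone carbonyl on C8 | O=C1OC(C)(C)O[C@]2(C)[C@H]1[C@H]3C[C@@H](O[Si](C)(C)C(C)(C)C)[C@H](CCCO[Si](C)(C)C(C)(C)C)[C@]32CCCO[Si](C)(C)C(C)(C)C
F2 | step 5 | methyl 2-[(1R,2S,3R,4R)-2-acetyl-4-(tert-butyldimethylsilyloxy)-2,3-bis[3-(tert-butyldimethylsilyloxy)propyl]cyclopentyl]acetate | COC(=O)C[C@H]1C[C@@H](O[Si](C)(C)C(C)(C)C)[C@H](CCCO[Si](C)(C)C(C)(C)C)[C@@]1(CCCO[Si](C)(C)C(C)(C)C)C(C)=O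
F3 | step 5 | (2R,3R,3aS,7aR)-2-(tert-butyldimethylsilyloxy)-3,3a-bis[3-(tert-butyldimethylsilyloxy)propyl]hexahydro-1H-indene-4,6(2H,5H)-dione | O=C1CC(=O)C[C@H]2C[C@@H](O[Si](C)(C)C(C)(C)C)[C@H](CCCO[Si](C)(C)C(C)(C)C)[C@]21CCCO[Si](C)(C)C(C)(C)C
F4 | step 5 | (2R,3R,3aS,7aR)-2-(tert-butyldimethylsilyloxy)-3,3a-bis[3-(tert-butyldimethylsilyloxy)propyl]-4-oxo-2,3,3a,4,7,7a-hexahydro-1H-inden-6-yl trifluoromethanesulfonate | O=C1C=C(OS(=O)(=O)C(F)(F)F)C[C@H]2C[C@@H](O[Si](C)(C)C(C)(C)C)[C@H](CCCO[Si](C)(C)C(C)(C)C)[C@]21CCCO[Si](C)(C)C(C)(C)C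
F5 | step 14 | (1R,2S,4S,6S,9S)-9-chloro-4-methyl-13-(2-nitrophenylsulfonyl)-8-oxo-13-azatricyclo[7.7.0.0^{1,6}]hexadecane-2,4-diyl diacetate | CC(=O)O[C@H]1C[C@@](C)(OC(C)=O)C[C@H]2CC(=O)[C@]3(Cl)CCCN(S(=O)(=O)c4ccccc4[N+](=O)[O-])CCC[C@@]321
F6 | step 11 | (1S,2S,4S,6R,8R,9R)-13-benzyl-8-(tert-butyldimethylsilyloxy)-4-methyl-13-azatricyclo[7.7.0.0^{1,6}]hexadecane-2,4-diyl diacetate | CC(=O)O[C@H]1C[C@@](C)(OC(C)=O)C[C@H]2C[C@@H](O[Si](C)(C)C(C)(C)C)[C@@H]3CCCN(Cc4ccccc4)CCC[C@@]321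
F7 | step 11 | (1S,2S,4S,6R,8R,9R)-8-(tert-butyldimethylsilyloxy)-4-methyl-13-azatricyclo[7.7.0.0^{1,6}]hexadecane-2,4-diyl diacetate | CC(=O)O[C@H]1C[C@@](C)(OC(C)=O)C[C@H]2C[C@@H](O[Si](C)(C)C(C)(C)C)[C@@H]3CCCNCCC[C@@]321
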